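The runs were generated by integration with made-up constants; the scatter is artificial.

Which loading of initiator leaves the most target after 8.0 d, and how much can that be?

the same everywhere: temperature 5 °C

| charge | starting material | partner | initiator | remark | time |
|---|---|---|---|---|---|
| south | 0.016 M | 0.64 equiv | 3.1 mol% | run made earlier |  |
| south-west | 0.0080 M | 0.95 equiv | 3.1 mol% | run made earlier |  |
| midnight | 0.016 M | 0.950 equiv | 5 mol% |  | 8.0 d |
| noon | 0.016 M | 0.950 equiv | 1.5 mol% |  | 8.0 d |
| dawn | 0.016 M | 0.950 equiv | 2 mol% |  | 8.0 d |
| autumn | 0.016 M | 0.950 equiv | 1 mol% |  | 8.0 d |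
| dusk | 0.016 M | 0.950 equiv | 3.1 mol% |  | 8.0 d |

| run | time / d | target / % | starting material / % |
|---|---|---|---|
| south | 1.25 | 36.5 | 53.4 |
| south | 2.50 | 44.0 | 30.6 |
| south | 4.00 | 44.7 | 20.8 |
| south | 5.00 | 42.8 | 16.1 |
| south-west | 0.417 | 17.7 | 82.4 |
| south-west | 0.833 | 30.1 | 64.9 |
| south-west | 2.08 | 55.1 | 32.7 |
| south-west | 5.00 | 75.8 | 2.2 |

(standard deviation of a reading: 0.5 percentage points)

* the flasks put in order of amount of target, in percent of the starting material charged, best first, at 8.0 d (midnight / noon / dawn / autumn / dusk)
* the same order at 10 h (midnight / noon / dawn / autumn / dusk)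
* the amount of target, in percent of the starting material charged of the flask you put first, at 8.0 d
* the amount of target, in percent of the starting material charged of the flask you put last, at 8.0 d



I assume that what the balance misses, M = target and starting material subtracted from the charge, consists of pairs, one target joined to one starting material. Partner left is then its charge minus target minus half of M. In south-west its pseudo-first-order constant λ reads 0.497 d⁻¹ at 2.08 d and 0.490 d⁻¹ at 5.00 d, nearly the same. South, at the same loading, twice the concentration and 0.64 equiv of partner, reads 0.868 d⁻¹. Since c(starting material) doubled along with c(initiator), it is my assumption that λ goes as c(initiator), to the power 0.806.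

If pairs form at k·c(starting material)·c(target), M grows with the mean of the product of the two fractions over the run. South-west, which lost 22.0%, gives k = 2.55 × 10⁻⁴ M⁻¹ s⁻¹, and south gives 2.57 × 10⁻⁴ M⁻¹ s⁻¹, close to it. South-west thus has 0.355 of what I carry, the loss number k·c(starting material)/λ; at fixed equivalents, a finished flask's target follows from it.

Midnight has 0.277, less than south-west, so I expect it above south-west's reading of 75.8%. I expect midnight's fractions to shrink less, so its mean is higher and its loss at least M scaled by the loss numbers, which on this reckoning puts an upper estimate of 82.8% on its target. Autumn has 1.01, more, so I place autumn between 37.4% and south-west's 75.8%, and its λ·t of 2.79 is larger than south-west's 2.48. My reckoning therefore puts midnight first and autumn last. The forecast, saying “about 2 mol% should be best”, gives dawn > noon > dusk > midnight > autumn with 62% and 50%, and midnight > dusk > dawn > noon > autumn at 10 h.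

Midnight gives 81.5% and autumn 63.0%, in the order midnight > dusk > dawn > noon > autumn, and midnight > dusk > dawn > noon > autumn at 10 h. Midnight ends with 17.9% as side product. Loss per loss number is 0.668 there and 0.366 in autumn, against 0.620 in south-west.

    initiator → 2 initiating radical (k = 3.04 × 10⁻⁷ s⁻¹, Ea = 108 kJ mol⁻¹)
    starting material + initiating radical → capped initiator + first chain carrier (k = 30600 M⁻¹ s⁻¹, Ea = 29.0 kJ mol⁻¹)
    partner + first chain carrier → target + second chain carrier (k = 4230 M⁻¹ s⁻¹, Ea = 21.0 kJ mol⁻¹)
    starting material + second chain carrier → by-product + first chain carrier (k = 98700 M⁻¹ s⁻¹, Ea = 16.0 kJ mol⁻¹)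
    first chain carrier → ended carrier (k = 0.0824 s⁻¹, Ea = 63.0 kJ mol⁻¹)
    2 first chain carrier → ended chains (k = 1.00 × 10⁷ M⁻¹ s⁻¹, Ea = 20.0 kJ mol⁻¹)
    starting material + target → side product (k = 2.27 × 10⁻⁴ M⁻¹ s⁻¹, Ea = 73.0 kJ mol⁻¹)
    (constants at 5 °C)

At 12 mol% of initiator, otherwise as midnight, the neighbour flask has a loss number of 0.137, below midnight's, which on this reckoning puts its target between 81.5% and 91.5%. The neighbour flask gives 87.0%.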